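The target does not keep. The flasks below differ in how and when their charges meet the heat.

all flasks: catalyst 20 mM
- dawn: starting material 0.40 M; reagent 0.44 M; temperature 10 °C; run made earlier
- autumn: starting material 0.27 M; reagent 0.44 M; temperature 25 °C; run made earlier
- dusk: starting material 0.60 M; reagent 0.44 M; temperature 10 °C; run made earlier
- west: starting material 0.40 M; reagent 0.440 M; temperature 25 °C; everything together at the start; time 5.0 d
- north: starting material 0.40 M; reagent 0.440 M (fed, over 4.0 d); temperature 25 °C; all else is in the flask from the start; the feed brings no volume worth counting; time 5.0 d
- south-east: starting material 0.40 M; reagent 0.440 M; everything together at the start at −5 °C, warmed to 25 °C at 4.0 d; time 5.0 d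
- south: starting material 0.40 M (fed, over 25 h); reagent 0.440 M; temperature 25 °C; all else is in the flask from the start; the feed brings no volume worth counting; time 5.0 d
- south-west: starting material 0.40 M (fed, over 4.0 d); reagent 0.440 M; the addition at −5 °C, then warmed to 25 °C; the feed brings no volume worth counting; time 5.0 d
- east: starting material 0.40 M; reagent 0.440 M (in portions, 5, over 4.0 d); temperature 25 °C; first portion at the start, last at 4.0 d; time 5.0 d

- dawn (time / d: target / %): 0.625: 79.6; 2.00: 71.9; 4.00: 54.3; 5.00: 49.2; 8.00: 28.1; 10.0: 19.8
- autumn (time / d: target / %): 0.625: 49.3; 1.25: 21.9; 2.08: 7.5; 2.50: 3.4; 3.00: 3.1; 4.00: 0.2
- dusk (time / d: target / %): 0.625: 65.7; 1.04: 61.6; 1.67: 58.3; 4.00: 40.6; 5.00: 34.7; 8.00: 21.8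

(each reading ± 1 percentage point)

- the flask that comes out highest in amount of target, in percent of the starting material charged, or "all alike" when all lie within 1.5 percentage points (west / north / south-east / south / south-west / east / all alike)
- target at the end, in percent of the starting material charged, west
- target at the end, in percent of the starting material charged, north
- target at the end, in percent of the starting material charged, south-east
- target at the end, in percent of the starting material charged, south
- target at the end, in percent of the starting material charged, south-west
- target at the end, in percent of the starting material charged, east

In the autumn run at 25 °C, the target falls from 49.3% to 7.5% between 0.625 d and 2.08 d, which reads as a first-order loss of 1.29 d⁻¹. At 10 °C the dawn run reads 0.148 d⁻¹ and the dusk run, with more starting material, 0.150 d⁻¹, so the loss does not seem to follow that charge.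

The fraction of target present at 4.0 d that is still there at 5.0 d, held at 25 °C, is 27.4%; I call it the warm-day survival. The balance of the smaller charge goes with it. Starting material is the limiting reagent, at 0.40 M against 0.440 M of reagent, and for a flask warmed at 4.0 d I multiply what that charge can become by the survival.

Two chemists dispute the flask. The first says that lateness counts: a feed keeps the target young. He supposes that in north the charge fed over 4.0 d turns as it comes, and he reckons the stock where feed meets loss at 19.3%; the warm day then cuts his figure to 5.29%, against 0.155% for west.

The second says that temperature counts. −5 °C lies as far below 10 °C as 25 °C lies above it, so he assumes the same factor and reckons a cold loss of 0.0170 d⁻¹. Over 4.0 d that is an exponent of 0.0680, far smaller than the 1.29 of the warm day. So he expects about 27.4% from south-east and from south-west.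

The forecast takes the second side, on the grounds that “Cold holds preserve the target”. It names south-west, with west 0.17%, north 4.3%, south-east 26.5%, south 0.35%, south-west 27.5% and east 6.5%. So it puts south-west higher than south-east, where the second chemist gives both one figure.

The flask highest in target is south-west: south-west 27.9%, south-east 26.1%, east 7.06%, north 5.13%, south 0.360%, west 0.160%.

    target → over-reaction product (k = 9.20 × 10⁻⁴ min⁻¹, Ea = 99.0 kJ mol⁻¹)
    starting material + reagent + catalyst → catalyst + target (k = 2.10 M⁻² min⁻¹, Ea = 55.0 kJ mol⁻¹)
    (constants at 25 °C)

Cold without a feed, in south-east, beats the feed in north. The first chemist keeps the flasks held at 25 °C, where north ends above west, and a gain of 1.8 percentage points for south-west over south-east. Now take south-west with 0.18 M of reagent. Reagent is then the smaller charge, so the balance allows 45.0% of the starting material charged, and the warm-day survival turns that into 12.3%. That neighbour ends with reagent at 0% of its own charge and, in percent of the starting material charged, starting material at 55.0%, over-reaction product at 33.2% and target at 11.8%.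

Readings and results stem from a simulated flask with constants of no real substance, noise included.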